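The methylidenecyclohexane ring (C1 quaternary, C2 exocyclic-methylene carbon, C3 methyl-bearing, C4–C6 methylenes) is cut at two opposite bonds, C1–C2 and C4–C5. A temporary ketone at C5 turns C1 into the β-carbon of an E-enone, so the ring can be assembled in one pot from three parts: a chiral alkylzinc reagent that also carries a vinyl bromide (C2–C4), carbon monoxide (C5) and an (E)-alkenyl iodide made from (S)-linalool (C6, C1 and the side chain). Carbonylative Negishi coupling makes C4–C5; a 6-endo reductive Heck closure then makes C1–C2 and sets the quaternary centre. Deoxygenation, Heck arylation, E-to-Z isomerisation and an o-quinone oxa-Michael ring closure finish the chromene.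

Key step: step 8

Remark: (S)-(+)-linalool and (S)-(+)-3-bromo-2-methylpropan-1-ol are taken as commercial materials of high enantiomeric purity; their stereocentres are carried into the target without a bond to them being broken.

Step 1
Reactants: 1 (S)-3-bromo-2-methylpropan-1-ol
Product: 2 (S)-3-bromo-2-methylpropanal
Conditions: Dess–Martin periodinane, CH2Cl2, 0 °C; used crude
Reagents that add atoms: none
Why: Dess–Martin oxidation stops at the aldehyde under non-basic conditions, so the α-stereocentre should not epimerise and HBr should not be eliminated.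

Step 2
Reactants: 2 (S)-3-bromo-2-methylpropanal
Product: 3 (S)-1,1,4-tribromo-3-methylbut-1-ene
Conditions: CBr4, PPh3, CH2Cl2, 0 °C
Reagents that add atoms: carbon tetrabromide, BrC(Br)(Br)Br
Why: Corey–Fuchs dibromo-olefination (Wittig-type, neutral) should convert the aldehyde into the 1,1-dibromoalkene without touching the stereocentre or the primary bromide.

Step 3
Reactants: 3 (S)-1,1,4-tribromo-3-methylbut-1-ene
Product: 5 (S)-4-bromo-3-methylbut-1-yne, via alkynyllithium 4 (not isolated)
Conditions: n-BuLi (2.05 equiv), THF, −78 °C; then H2O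
Reagents that add atoms: none
Why: Second stage of the Corey–Fuchs alkyne synthesis (Br/Li exchange, 1,2-shift, deprotonation); at −78 °C exchange at the dibromoalkene should be much faster than attack on the primary alkyl bromide.

Step 4
Reactants: 5 (S)-4-bromo-3-methylbut-1-yne
Product: 7 (R)-2,4-dibromo-3-methylbut-1-ene, via alkenylborane 6 (not isolated)
Conditions: B-bromo-9-BBN, CH2Cl2, 0 °C; then AcOH, 0 to 25 °C
Reagents that add atoms: 9-bromo-9-borabicyclo[3.3.1]nonane, BrB1C2CCCC1CCC2
Why: Syn-bromoboration of the terminal alkyne puts bromine on the internal carbon and boron on the terminal carbon, and protodeboronation gives the 2-bromoalk-1-ene; the stereocentre is untouched (its descriptor changes only because the priorities change).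

Step 5
Reactants: 8 (S)-(+)-linalool
Product: 10 (5S)-5-ethenyl-5-methyloxolan-2-ol, via hydroxy aldehyde 9 (not isolated)
Conditions: O3 (1 equiv), CH2Cl2/MeOH, −78 °C; then Me2S, −78 to 25 °C
Reagents that add atoms: ozone, [O-][O+]=O
Why: Ozonolysis should cleave the electron-rich trisubstituted alkene much faster than the vinyl group, and the hydroxy aldehyde closes to the lactol; the carbinol centre is not involved.

Step 6
Reactants: 10 (5S)-5-ethenyl-5-methyloxolan-2-ol
Product: 11 (3S)-3-methylhept-1-en-6-yn-3-ol
Conditions: dimethyl (1-diazo-2-oxopropyl)phosphonate, K2CO3, MeOH, 0 to 25 °C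
Reagents that add atoms: dimethyl (1-diazo-2-oxopropyl)phosphonate, CC(=O)C(=[N+]=[N-])P(=O)(OC)OC
Why: Seyferth–Gilbert homologation with the Ohira–Bestmann reagent should convert the open-chain aldehyde form of the lactol into the terminal alkyne under mild base.

Step 7
Reactants: 11 (3S)-3-methylhept-1-en-6-yn-3-ol
Product: 13 (3S,6E)-7-iodo-3,6-dimethylhepta-1,6-dien-3-ol, via alkenylalane 12 (not isolated)
Conditions: Me3Al (3 equiv), Cp2ZrCl2 (0.3 equiv), CH2Cl2, 0 to 25 °C; then I2, THF, −30 °C
Reagents that add atoms: trimethylaluminium, C[Al](C)C; iodine, II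
Why: Zirconium-catalysed carboalumination (Negishi) adds methyl and aluminium syn across the terminal alkyne and iodinolysis with retention gives the E-alkenyl iodide; one equivalent of Me3Al masks the hydroxyl as its aluminium alkoxide.

Step 8
Reactants: 7 (R)-2,4-dibromo-3-methylbut-1-ene; 13 (3S,6E)-7-iodo-3,6-dimethylhepta-1,6-dien-3-ol
Product: 16 (3S,5R)-3-[(3S)-3-hydroxy-3-methylpent-4-en-1-yl]-3,5-dimethyl-4-methylidenecyclohexan-1-one, via alkylzinc bromide 14 (not isolated), via dienone 15 (not isolated)
Conditions: Zn dust, LiCl, THF, 40 °C; then 13, Pd(PPh3)4 (5 mol%), CO (1 atm), 25 °C; then Ar purge, HCO2Na, DMF, 80 °C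
Reagents that add atoms: carbon monoxide, [C-]#[O+]
Why: Proposed new method: the alkylzinc bromide 14 (zinc inserts only into the primary C–Br bond) undergoes palladium-catalysed carbonylative Negishi coupling with iodide 13 (oxidative addition, CO insertion, transmetalation, reductive elimination) to give E-dienone 15, and after CO is purged the same zerovalent palladium inserts into the vinyl C–Br bond, the alkenylpalladium adds to the enone β-carbon and formate turns the palladium enolate over. The closest known reaction types are the carbonylative Negishi ketone synthesis and the intramolecular reductive Heck (conjugate-addition) cyclisation of a halide tethered to the carbonyl carbon of an enone; running both in one flask and forming a quaternary centre in this mode are the new elements. The ring closes in the 6-endo-trig mode. The new quaternary stereocentre is controlled by the E geometry of 15, which places the side chain (trans to the carbonyl) equatorial and the methyl axial, together with the existing methyl-bearing centre, whose methyl must stay equatorial because the other face would force a 1,3-diaxial methyl–methyl contact; the trans-dimethyl isomer should result. The step needs the alkenyl iodide to react before the vinyl bromide (secured by the much faster oxidative addition of C–I at 25 °C), carbonylative instead of direct coupling (secured by the CO atmosphere) and 6-endo instead of 5-exo closure (secured by the polarisation of the enone and by the tertiary alkylpalladium that 5-exo would need). β-Hydride elimination cannot intervene because the carbon attacked becomes quaternary.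

Step 9
Reactants: 16 (3S,5R)-3-[(3S)-3-hydroxy-3-methylpent-4-en-1-yl]-3,5-dimethyl-4-methylidenecyclohexan-1-one
Product: 18 (3S)-5-[(1R,3R)-1,3-dimethyl-2-methylidenecyclohexyl]-3-methylpent-1-en-3-ol, via tosylhydrazone 17 (not isolated)
Conditions: TsNHNH2, EtOH, 50 °C; then catecholborane, CHCl3, 0 °C; then NaOAc·3H2O, 60 °C
Reagents that add atoms: none
Why: Reduction of the tosylhydrazone of the unhindered ketone with catecholborane and acetate-induced loss of sulfinate and N2 (a mild Wolff–Kishner-type deoxygenation) should remove the carbonyl without moving the non-conjugated alkenes or touching the stereocentres.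

Step 10
Reactants: 19 2-hydroxy-5-methoxybenzaldehyde
Product: 20 2-hydroxy-3-iodo-5-methoxybenzaldehyde
Conditions: N-iodosuccinimide, TsOH (cat.), MeCN, 25 °C
Reagents that add atoms: N-iodosuccinimide, O=C1CCC(=O)N1I
Why: Electrophilic aromatic iodination is directed ortho to the free phenol, the para position being blocked by the methoxy group.

Step 11
Reactants: 20 2-hydroxy-3-iodo-5-methoxybenzaldehyde
Product: 21 3-iodo-5-methoxybenzene-1,2-diol
Conditions: H2O2 (30% aq), NaOH, THF/H2O, 0 °C
Reagents that add atoms: hydrogen peroxide, OO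
Why: Dakin oxidation: hydroperoxide adds to the ortho-hydroxybenzaldehyde, the aryl group migrates and the formate is hydrolysed to the catechol.

Step 12
Reactants: 21 3-iodo-5-methoxybenzene-1,2-diol
Product: 22 3-iodo-5-methoxy-1,2-phenylene diacetate
Conditions: Ac2O, pyridine, DMAP (cat.), CH2Cl2, 0 °C
Reagents that add atoms: acetic anhydride, CC(=O)OC(C)=O
Why: Acetylation protects the air-sensitive catechol through the palladium and photochemical steps and is removed later by mild methanolysis.

Step 13
Reactants: 18 (3S)-5-[(1R,3R)-1,3-dimethyl-2-methylidenecyclohexyl]-3-methylpent-1-en-3-ol; 22 3-iodo-5-methoxy-1,2-phenylene diacetate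
Product: 23 3-[(1E,3S)-5-[(1R,3R)-1,3-dimethyl-2-methylidenecyclohexyl]-3-hydroxy-3-methylpent-1-en-1-yl]-5-methoxy-1,2-phenylene diacetate
Conditions: Pd(OAc)2 (5 mol%), Bu4NCl, NaHCO3, DMF, 60 °C
Reagents that add atoms: none
Why: Mizoroki–Heck reaction: the aryl group adds to the terminal carbon of the unhindered vinyl group and syn β-hydride elimination gives the E-styrene; the hindered exocyclic methylene should not react and the tertiary carbinol centre is untouched.

Step 14
Reactants: 23 3-[(1E,3S)-5-[(1R,3R)-1,3-dimethyl-2-methylidenecyclohexyl]-3-hydroxy-3-methylpent-1-en-1-yl]-5-methoxy-1,2-phenylene diacetate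
Product: 24 3-[(1Z,3S)-5-[(1R,3R)-1,3-dimethyl-2-methylidenecyclohexyl]-3-hydroxy-3-methylpent-1-en-1-yl]-5-methoxy-1,2-phenylene diacetate
Conditions: fac-Ir(ppy)3 (1 mol%), MeCN, blue LEDs (450 nm), 25 °C
Reagents that add atoms: none
Why: Photocatalytic E-to-Z isomerisation by triplet energy transfer: the planar E-styrene is sensitised, whereas the Z isomer is twisted by allylic strain, is sensitised less well and should accumulate.

Step 15
Reactants: 24 3-[(1Z,3S)-5-[(1R,3R)-1,3-dimethyl-2-methylidenecyclohexyl]-3-hydroxy-3-methylpent-1-en-1-yl]-5-methoxy-1,2-phenylene diacetate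
Product: 27 (2S)-2-[2-[(1R,3R)-1,3-dimethyl-2-methylidenecyclohexyl]ethyl]-8-methoxy-2-methyl-2H-chromene-5,6-diol, via catechol 25 (not isolated), via o-quinone 26 (not isolated)
Conditions: K2CO3 (cat.), MeOH, 0 °C, Ar; then evaporation, Ag2O, MgSO4, Et2O, 0 to 25 °C; work-up with aq Na2S2O4
Reagents that add atoms: none
Why: Methanolysis frees the catechol, Ag2O oxidises it to the o-quinone, and the Z-alkene holds the tertiary hydroxyl over C8a so that an intramolecular oxa-Michael addition (6-endo) and tautomerisation should give the chromene-5,6-diol; the C–O bond of the carbinol is never broken, so C2 keeps the S configuration from linalool.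

Compound list
1 | (S)-3-bromo-2-methylpropan-1-ol | OC[C@H](C)CBr | starting material
2 | (S)-3-bromo-2-methylpropanal | O=C[C@H](C)CBr | intermediate
3 | (S)-1,1,4-tribromo-3-methylbut-1-ene | BrC(Br)=C[C@H](C)CBr | intermediate
4 | lithium (S)-4-bromo-3-methylbut-1-yn-1-ide | [Li]C#C[C@H](C)CBr | intermediate
5 | (S)-4-bromo-3-methylbut-1-yne | C#C[C@H](C)CBr | intermediate
6 | 9-[(1Z,3R)-2,4-dibromo-3-methylbut-1-en-1-yl]-9-borabicyclo[3.3.1]nonane | Br/C(=C\B1C2CCCC1CCC2)[C@H](C)CBr | intermediate
7 | (R)-2,4-dibromo-3-methylbut-1-ene | C=C(Br)[C@H](C)CBr | intermediate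
8 | (S)-(+)-linalool, (3S)-3,7-dimethylocta-1,6-dien-3-ol | C=C[C@@](C)(O)CCC=C(C)C | starting material
9 | (4S)-4-hydroxy-4-methylhex-5-enal | O=CCC[C@@](O)(C)C=C | intermediate
10 | (5S)-5-ethenyl-5-methyloxolan-2-ol (anomer mixture) | OC1CC[C@@](C)(C=C)O1 | intermediate
11 | (3S)-3-methylhept-1-en-6-yn-3-ol | C#CCC[C@@](O)(C)C=C | intermediate
12 | [(1E,5S)-5-[(dimethylalumanyl)oxy]-2,5-dimethylhepta-1,6-dien-1-yl]dimethylalumane | C[Al](C)/C=C(\C)CC[C@@](O[Al](C)C)(C)C=C | intermediate
13 | (3S,6E)-7-iodo-3,6-dimethylhepta-1,6-dien-3-ol | I/C=C(\C)CC[C@@](O)(C)C=C | intermediate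
14 | [(2R)-3-bromo-2-methylbut-3-en-1-yl]zinc bromide | C=C(Br)[C@H](C)C[Zn]Br | intermediate
15 | (3R,6E,10S)-2-bromo-10-hydroxy-3,7,10-trimethyldodeca-1,6,11-trien-5-one | C=C(Br)[C@H](C)CC(=O)/C=C(\C)CC[C@@](O)(C)C=C | intermediate
16 | (3S,5R)-3-[(3S)-3-hydroxy-3-methylpent-4-en-1-yl]-3,5-dimethyl-4-methylidenecyclohexan-1-one | C=C1[C@H](C)CC(=O)C[C@]1(C)CC[C@@](O)(C)C=C | intermediate
17 | N'-[(3S,5R)-3-[(3S)-3-hydroxy-3-methylpent-4-en-1-yl]-3,5-dimethyl-4-methylidenecyclohexylidene]-4-methylbenzenesulfonohydrazide | C=C1[C@H](C)CC(=NNS(=O)(=O)c2ccc(C)cc2)C[C@]1(C)CC[C@@](O)(C)C=C | intermediate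
18 | (3S)-5-[(1R,3R)-1,3-dimethyl-2-methylidenecyclohexyl]-3-methylpent-1-en-3-ol | C=C1[C@H](C)CCC[C@]1(C)CC[C@@](O)(C)C=C | intermediate
19 | 2-hydroxy-5-methoxybenzaldehyde | COc1ccc(O)c(C=O)c1 | starting material
20 | 2-hydroxy-3-iodo-5-methoxybenzaldehyde | COc1cc(I)c(O)c(C=O)c1 | intermediate
21 | 3-iodo-5-methoxybenzene-1,2-diol | COc1cc(O)c(O)c(I)c1 | intermediate
22 | 3-iodo-5-methoxy-1,2-phenylene diacetate | COc1cc(I)c(OC(C)=O)c(OC(C)=O)c1 | intermediate
23 | 3-[(1E,3S)-5-[(1R,3R)-1,3-dimethyl-2-methylidenecyclohexyl]-3-hydroxy-3-methylpent-1-en-1-yl]-5-methoxy-1,2-phenylene diacetate | C=C1[C@H](C)CCC[C@]1(C)CC[C@@](O)(C)/C=C/c1cc(OC)cc(OC(C)=O)c1OC(C)=O | intermediate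
24 | 3-[(1Z,3S)-5-[(1R,3R)-1,3-dimethyl-2-methylidenecyclohexyl]-3-hydroxy-3-methylpent-1-en-1-yl]-5-methoxy-1,2-phenylene diacetate | C=C1[C@H](C)CCC[C@]1(C)CC[C@@](O)(C)/C=C\c1cc(OC)cc(OC(C)=O)c1OC(C)=O | intermediate
25 | 3-[(1Z,3S)-5-[(1R,3R)-1,3-dimethyl-2-methylidenecyclohexyl]-3-hydroxy-3-methylpent-1-en-1-yl]-5-methoxybenzene-1,2-diol | C=C1[C@H](C)CCC[C@]1(C)CC[C@@](O)(C)/C=C\c1cc(OC)cc(O)c1O | intermediate
26 | 3-[(1Z,3S)-5-[(1R,3R)-1,3-dimethyl-2-methylidenecyclohexyl]-3-hydroxy-3-methylpent-1-en-1-yl]-5-methoxycyclohexa-3,5-diene-1,2-dione | C=C1[C@H](C)CCC[C@]1(C)CC[C@@](O)(C)/C=C\C1=CC(OC)=CC(=O)C1=O | intermediate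
27 | (2S)-2-[2-[(1R,3R)-1,3-dimethyl-2-methylidenecyclohexyl]ethyl]-8-methoxy-2-methyl-2H-chromene-5,6-diol | C=C1[C@H](C)CCC[C@]1(C)CC[C@@]1(C)C=Cc2c(O)c(O)cc(OC)c2O1 | target

Total step count: 15. Longest linear sequence: 9 steps (steps 1–4, 8, 9, 13, 14, 15).

Steps most likely to fail

Step 8. Three processes may divert the sequence: direct (non-carbonylative) coupling of the zinc reagent, reduction of the alkenylpalladium by formate before it inserts (hydrodebromination), and 5-exo instead of 6-endo insertion. The fallback sets out from 7 and 13 and separates the two events with known chemistry. The carbonylative Negishi coupling is run alone and dienone 15 is isolated. The ring is then closed by a tin hydride-mediated 6-endo-trig vinyl radical cyclisation (Bu3SnH, AIBN, benzene, 80 °C, slow addition), which is governed by the same E geometry and the same equatorial preference of the existing methyl group. The route is rejoined at 16; no compound outside the compound list is made (F0).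

Step 15. Once the acetates are removed, the Z-configured hydroxystyryl carbinol may ionise at the tertiary allylic position and close through the neighbouring phenol oxygen, which would give the wrong ring oxygen and erase C2. The o-quinone may also be consumed by intermolecular addition or oligomerisation before the hindered hydroxyl adds. The fallback sets out from 18. Hydroboration of the vinyl group with 9-BBN and B-alkyl Suzuki–Miyaura coupling with 22 (Pd(dppf)Cl2, K3PO4) should give 3-[(3S)-5-[(1R,3R)-1,3-dimethyl-2-methylidenecyclohexyl]-3-hydroxy-3-methylpentyl]-5-methoxy-1,2-phenylene diacetate F1, which has no allylic carbinol and cannot ionise. Methanolysis and Ag2O oxidation then close the ring on the flexible saturated tether to (2S)-2-[2-[(1R,3R)-1,3-dimethyl-2-methylidenecyclohexyl]ethyl]-8-methoxy-2-methyl-3,4-dihydro-2H-chromene-5,6-diol F2. Dehydrogenation of C3–C4 with DDQ (through the o-quinone and its quinone methide tautomer) and dithionite work-up rejoin the route at 27.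

Step 14. The photostationary state may not favour the Z isomer enough, or the styrene may dimerise by [2+2] addition under sensitisation. The fallback sets out from 23 and moves the isomerisation behind the oxidation. Methanolysis should give 3-[(1E,3S)-5-[(1R,3R)-1,3-dimethyl-2-methylidenecyclohexyl]-3-hydroxy-3-methylpent-1-en-1-yl]-5-methoxybenzene-1,2-diol F3, which cannot cyclise through the phenol because of its E geometry. Ag2O then gives 3-[(1E,3S)-5-[(1R,3R)-1,3-dimethyl-2-methylidenecyclohexyl]-3-hydroxy-3-methylpent-1-en-1-yl]-5-methoxycyclohexa-3,5-diene-1,2-dione F4. Irradiation with visible light, absorbed by the quinone itself without a sensitiser, isomerises the double bond. The Z isomer is removed irreversibly by the oxa-Michael closure, so the position of the photostationary state no longer matters. The route is rejoined at 26.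

Further compounds
F0 | step 8 | none | none
F1 | step 15 | 3-[(3S)-5-[(1R,3R)-1,3-dimethyl-2-methylidenecyclohexyl]-3-hydroxy-3-methylpentyl]-5-methoxy-1,2-phenylene diacetate | C=C1[C@H](C)CCC[C@]1(C)CC[C@@](O)(C)CCc1cc(OC)cc(OC(C)=O)c1OC(C)=O
F2 | step 15 | (2S)-2-[2-[(1R,3R)-1,3-dimethyl-2-methylidenecyclohexyl]ethyl]-8-methoxy-2-methyl-3,4-dihydro-2H-chromene-5,6-diol | C=C1[C@H](C)CCC[C@]1(C)CC[C@@]1(C)CCc2c(O)c(O)cc(OC)c2O1
F3 | step 14 | 3-[(1E,3S)-5-[(1R,3R)-1,3-dimethyl-2-methylidenecyclohexyl]-3-hydroxy-3-methylpent-1-en-1-yl]-5-methoxybenzene-1,2-diol | C=C1[C@H](C)CCC[C@]1(C)CC[C@@](O)(C)/C=C/c1cc(OC)cc(O)c1O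
F4 | step 14 | 3-[(1E,3S)-5-[(1R,3R)-1,3-dimethyl-2-methylidenecyclohexyl]-3-hydroxy-3-methylpent-1-en-1-yl]-5-methoxycyclohexa-3,5-diene-1,2-dione | C=C1[C@H](C)CCC[C@]1(C)CC[C@@](O)(C)/C=C/C1=CC(OC)=CC(=O)C1=O
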